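**Retrosynthetic overview**
1. Structural feature: ring A is a β-resorcylic acid (C1 CO2H, C2 OH, C3 H, C4 OH, C5 O-aryl, C6 CH2C(O)C5H11). One H2 below it lies a 2,4-dioxocyclohexanecarboxylate, in which C3–C4–C5–C6 is an α-aryloxy methyl enone and C1–C2 plus the carboxyl is a malonate.
2. Key disconnection: bonds C1–C6 (conjugate addition) and C2–C3 (Claisen acylation) lead back to the aryloxy enone and dibenzyl malonate. The C5–O–C8' ether is carried in, so no diaryl ether coupling is needed.
3. Enone: C5=C6 comes from a Horner–Wadsworth–Emmons olefination of an α-aryloxy-β-ketophosphonate with dioxolane-masked 3-oxooctanal, which fixes C5 and not the methyl group (C3) as the olefination site. The C5–O bond comes from rhodium carbenoid O–H insertion into the 8-hydroxyisocoumarin.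
4. Ring B unit: lateral lithiation and Weinreb acylation of MOM-protected methyl 2-hydroxy-4-methoxy-6-methylbenzoate, then enol lactonisation.
5. Ring order: benzene ring B is bought, the pyranone ring closes in step 4, ring A closes in step 9 and is aromatised in step 10. Ketal hydrolysis and then benzyl hydrogenolysis finish the route.

Key step: step 9

Remark on the chemistry: the target has no stereocentre and no stereogenic double bond. The stereocentres of 11, 18 and 19 and the alkene geometry of 15 are transient, so racemates and isomer mixtures are carried forward.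

**Step 1**
Reactants: 1 methyl 2-hydroxy-4-methoxy-6-methylbenzoate
Product: 2 methyl 4-methoxy-2-(methoxymethoxy)-6-methylbenzoate
Conditions: NaH, MOMCl, DMF, 0 °C to rt
Reagents that add atoms: chloromethyl methyl ether (MOMCl), COCCl
Why: Williamson-type O-alkylation of the sodium phenoxide with a very reactive chloromethyl ether masks the acidic chelated OH before the carbanion chemistry of step 3.

**Step 2**
Reactants: 3 hexanoyl chloride
Product: 4 N-methoxy-N-methylhexanamide
Conditions: MeNH(OMe)·HCl, Et3N (2.2 equiv), CH2Cl2, 0 °C to rt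
Reagents that add atoms: N,O-dimethylhydroxylamine hydrochloride, CNOC.Cl
Why: N-acylation of the hydroxylamine by the acid chloride is the standard preparation of a Weinreb amide.

**Step 3**
Reactants: 2 methyl 4-methoxy-2-(methoxymethoxy)-6-methylbenzoate; 4 N-methoxy-N-methylhexanamide
Product: 7 methyl 4-methoxy-2-(methoxymethoxy)-6-(2-oxoheptyl)benzoate, via benzylic lithium species 5 (not isolated), via lithium tetrahedral adduct 6 (not isolated)
Conditions: LiN(iPr)2 (LDA, 1.1 equiv), THF, –78 °C; then 4, –78 °C; AcOH quench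
Reagents that add atoms: none
Why: Lateral lithiation of an ortho-toluate is followed by a Weinreb ketone synthesis, in which the chelated adduct 6 persists until the quench, so neither double addition nor proton exchange with the product ketone can occur.

**Step 4**
Reactants: 7 methyl 4-methoxy-2-(methoxymethoxy)-6-(2-oxoheptyl)benzoate
Product: 9 8-hydroxy-6-methoxy-3-pentyl-1H-isochromen-1-one, via phenolic keto ester 8 (not isolated)
Conditions: 3 M aq HCl, THF, 50 °C; solvent swap; p-TsOH·H2O (10 mol %), toluene, reflux (Dean–Stark)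
Reagents that add atoms: none
Why: Acid hydrolysis of the MOM acetal is followed by acid-catalysed enol lactonisation (6-exo-trig attack of the ketone enol oxygen on the ester), driven by removal of methanol and by the conjugated pyranone that forms.

**Step 5**
Reactants: 9 8-hydroxy-6-methoxy-3-pentyl-1H-isochromen-1-one; 10 dimethyl (1-diazo-2-oxopropyl)phosphonate
Product: 11 dimethyl {1-[(6-methoxy-1-oxo-3-pentyl-1H-isochromen-8-yl)oxy]-2-oxopropyl}phosphonate (racemic)
Conditions: Rh2(OAc)4 (2 mol %), toluene, 80 °C, slow addition of 10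
Reagents that add atoms: none
Why: In this rhodium carbenoid O–H insertion the phenol oxygen traps the acceptor/acceptor carbenoid (oxonium ylide, then proton shift) faster than the trisubstituted, electron-poor C3=C4 bond can, and the new stereocentre is racemic and disappears in step 8.

**Step 6**
Reactants: 12 methyl 3-oxooctanoate
Product: 13 methyl 2-(2-pentyl-1,3-dioxolan-2-yl)acetate
Conditions: HOCH2CH2OH, p-TsOH·H2O (cat.), toluene, reflux, Dean–Stark
Reagents that add atoms: ethylene glycol, OCCO
Why: Acid-catalysed ketalisation of a β-keto ester with azeotropic removal of water is selective for the ketone carbonyl.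

**Step 7**
Reactants: 13 methyl 2-(2-pentyl-1,3-dioxolan-2-yl)acetate
Product: 14 2-(2-pentyl-1,3-dioxolan-2-yl)acetaldehyde
Conditions: iBu2AlH (1.05 equiv), CH2Cl2, –78 °C; aq potassium sodium tartrate
Reagents that add atoms: none
Why: In this partial ester reduction the aluminium hemiacetal, stabilised by a dioxolane oxygen, holds at –78 °C and releases the aldehyde only on work-up; 14 is used at once.

**Step 8**
Reactants: 11 dimethyl {1-[(6-methoxy-1-oxo-3-pentyl-1H-isochromen-8-yl)oxy]-2-oxopropyl}phosphonate; 14 2-(2-pentyl-1,3-dioxolan-2-yl)acetaldehyde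
Product: 15 (Z)-3-[(6-methoxy-1-oxo-3-pentyl-1H-isochromen-8-yl)oxy]-5-(2-pentyl-1,3-dioxolan-2-yl)pent-3-en-2-one
Conditions: LiCl, iPr2NEt, MeCN, 0 °C to rt
Reagents that add atoms: none
Why: Under Masamune–Roush Horner–Wadsworth–Emmons conditions the lithium-chelated phosphonate, acidified by P=O, C=O and OAr, is deprotonated by an amine mild enough for the β-ketal aldehyde and the enol lactone; the Z isomer (acetyl trans to the chain) is expected, and any E isomer gives the same adduct in step 9.

**Step 9**
Reactants: 15 (Z)-3-[(6-methoxy-1-oxo-3-pentyl-1H-isochromen-8-yl)oxy]-5-(2-pentyl-1,3-dioxolan-2-yl)pent-3-en-2-one; 16 dibenzyl malonate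
Product: 19 benzyl 5-[(6-methoxy-1-oxo-3-pentyl-1H-isochromen-8-yl)oxy]-2,4-dioxo-6-[(2-pentyl-1,3-dioxolan-2-yl)methyl]cyclohexane-1-carboxylate (diastereomer mixture), via sodium dibenzyl malonate 17 (not isolated), via open-chain Michael adduct 18 (not isolated)
Conditions: NaH (1.1 equiv), 16 (1.2 equiv), THF, 0 °C; add 15, rt then 60 °C; cold 1 M HCl to pH 4
Reagents that add atoms: none
Why: Malonate anion 17 adds to the enone β-carbon (bond C1–C6); proton exchange within 18 gives a small share of the methyl ketone enolate (C3), which acylates on one benzyl ester (bond C2–C3), and the expelled benzyloxide at once deprotonates the new 1,3-dione, which makes the reversible sequence irreversible. The closest known reaction type is the Michael–Claisen annulation of malonates with alk-3-en-2-ones to 6-alkyl-2,4-dioxocyclohexanecarboxylates, as in the classical olivetol route. Ring A closes by a 6-(enolendo)-exo-trig acyl substitution. C1, C5 and C6 form without control (C1 and C5 are epimerisable) and all three become sp2 carbons in step 10, so no controlling element is needed. Conjugate addition should prevail because 1,2-addition of a stabilised anion is reversible, and the Claisen regiochemistry is fixed because the C5 enolate could reach a malonate ester only through a four-membered ring. One equivalent of base leaves no free alkoxide; the lactone carbonyl is deactivated by the C6' methoxy and C8' aryloxy donors and its attack by the C5 enolate would create a quaternary centre; and dioxolane opening after γ-deprotonation is reversible because the alkoxide stays tethered.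

**Step 10**
Reactants: 19 benzyl 5-aryloxy-2,4-dioxo-6-[(2-pentyl-1,3-dioxolan-2-yl)methyl]cyclohexane-1-carboxylate
Product: 20 benzyl 2,4-dihydroxy-5-[(6-methoxy-1-oxo-3-pentyl-1H-isochromen-8-yl)oxy]-6-[(2-pentyl-1,3-dioxolan-2-yl)methyl]benzoate
Conditions: DDQ (1.05 equiv), dry 1,4-dioxane, rt to 60 °C
Reagents that add atoms: none
Why: In this quinone dehydrogenation of a dihydroresorcylate, hydride abstraction from the tertiary C6–H, allylic to the C1=C2 β-keto ester enol, then loss of the C5 proton and tautomerisation give the arene, while dry neutral conditions spare the dioxolane.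

**Step 11**
Reactants: 20 benzyl 2,4-dihydroxy-5-aryloxy-6-[(2-pentyl-1,3-dioxolan-2-yl)methyl]benzoate
Product: 21 benzyl 2,4-dihydroxy-5-[(6-methoxy-1-oxo-3-pentyl-1H-isochromen-8-yl)oxy]-6-(2-oxoheptyl)benzoate (benzyl β-collatolate)
Conditions: 1 M aq HCl, THF, rt
Reagents that add atoms: water, O
Why: Mild acid hydrolysis of a dialkyl ketone dioxolane is done while C1 is still a benzyl ester, so neither decarboxylation of a free resorcylic acid nor enol lactonisation of ring A (which needed hot p-TsOH in step 4) should compete.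

**Step 12**
Reactants: 21 benzyl β-collatolate
Product: 22 β-collatolic acid
Conditions: H2 (1 atm), Pd/C (10 wt %), EtOAc, rt, stopped after one equivalent of H2
Reagents that add atoms: none
Why: Catalytic hydrogenolysis of the benzyl ester under neutral conditions is much faster than saturation of the trisubstituted, conjugated C3'=C4' bond of the isocoumarin or reduction of the dialkyl ketone, and it releases the keto acid without acid or base.

**Compound list**
1 | methyl 2-hydroxy-4-methoxy-6-methylbenzoate | COC(=O)c1c(C)cc(OC)cc1O | starting material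
2 | methyl 4-methoxy-2-(methoxymethoxy)-6-methylbenzoate | COC(=O)c1c(C)cc(OC)cc1OCOC | intermediate
3 | hexanoyl chloride | CCCCCC(=O)Cl | starting material
4 | N-methoxy-N-methylhexanamide | CCCCCC(=O)N(C)OC | intermediate
5 | benzylic lithium derivative of 2 | [Li]Cc1cc(OC)cc(OCOC)c1C(=O)OC | intermediate (not isolated)
6 | lithium tetrahedral adduct of 5 and 4 | [Li+].CCCCCC([O-])(Cc1cc(OC)cc(OCOC)c1C(=O)OC)N(C)OC | intermediate (not isolated)
7 | methyl 4-methoxy-2-(methoxymethoxy)-6-(2-oxoheptyl)benzoate | CCCCCC(=O)Cc1cc(OC)cc(OCOC)c1C(=O)OC | intermediate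
8 | methyl 2-hydroxy-4-methoxy-6-(2-oxoheptyl)benzoate | CCCCCC(=O)Cc1cc(OC)cc(O)c1C(=O)OC | intermediate (not isolated)
9 | 8-hydroxy-6-methoxy-3-pentyl-1H-isochromen-1-one | CCCCCc1cc2cc(OC)cc(O)c2c(=O)o1 | intermediate
10 | dimethyl (1-diazo-2-oxopropyl)phosphonate | CC(=O)C(=[N+]=[N-])P(=O)(OC)OC | starting material
11 | dimethyl {1-[(6-methoxy-1-oxo-3-pentyl-1H-isochromen-8-yl)oxy]-2-oxopropyl}phosphonate (racemic) | CC(=O)C(Oc1cc(OC)cc2cc(CCCCC)oc(=O)c12)P(=O)(OC)OC | intermediate
12 | methyl 3-oxooctanoate | CCCCCC(=O)CC(=O)OC | starting material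
13 | methyl 2-(2-pentyl-1,3-dioxolan-2-yl)acetate | CCCCCC1(CC(=O)OC)OCCO1 | intermediate
14 | 2-(2-pentyl-1,3-dioxolan-2-yl)acetaldehyde | CCCCCC1(CC=O)OCCO1 | intermediate
15 | (Z)-3-[(6-methoxy-1-oxo-3-pentyl-1H-isochromen-8-yl)oxy]-5-(2-pentyl-1,3-dioxolan-2-yl)pent-3-en-2-one | CC(=O)/C(Oc1cc(OC)cc2cc(CCCCC)oc(=O)c12)=C/CC1(CCCCC)OCCO1 | intermediate
16 | dibenzyl malonate | O=C(CC(=O)OCc1ccccc1)OCc1ccccc1 | starting material
17 | sodium dibenzyl malonate | [Na+].O=C(OCc1ccccc1)[CH-]C(=O)OCc1ccccc1 | intermediate (not isolated)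
18 | dibenzyl 2-{3-[(6-methoxy-1-oxo-3-pentyl-1H-isochromen-8-yl)oxy]-4-oxo-1-(2-pentyl-1,3-dioxolan-2-yl)pentan-2-yl}propanedioate (diastereomer mixture) | CC(=O)C(Oc1cc(OC)cc2cc(CCCCC)oc(=O)c12)C(CC1(CCCCC)OCCO1)C(C(=O)OCc1ccccc1)C(=O)OCc1ccccc1 | intermediate (not isolated)
19 | benzyl 5-[(6-methoxy-1-oxo-3-pentyl-1H-isochromen-8-yl)oxy]-2,4-dioxo-6-[(2-pentyl-1,3-dioxolan-2-yl)methyl]cyclohexane-1-carboxylate (diastereomer mixture) | O=C(OCc1ccccc1)C1C(=O)CC(=O)C(Oc2cc(OC)cc3cc(CCCCC)oc(=O)c23)C1CC1(CCCCC)OCCO1 | intermediate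
20 | benzyl 2,4-dihydroxy-5-[(6-methoxy-1-oxo-3-pentyl-1H-isochromen-8-yl)oxy]-6-[(2-pentyl-1,3-dioxolan-2-yl)methyl]benzoate | O=C(OCc1ccccc1)c1c(O)cc(O)c(Oc2cc(OC)cc3cc(CCCCC)oc(=O)c23)c1CC1(CCCCC)OCCO1 | intermediate
21 | benzyl 2,4-dihydroxy-5-[(6-methoxy-1-oxo-3-pentyl-1H-isochromen-8-yl)oxy]-6-(2-oxoheptyl)benzoate | CCCCCC(=O)Cc1c(Oc2cc(OC)cc3cc(CCCCC)oc(=O)c23)c(O)cc(O)c1C(=O)OCc1ccccc1 | intermediate
22 | β-collatolic acid | CCCCCC(=O)Cc1c(Oc2cc(OC)cc3cc(CCCCC)oc(=O)c23)c(O)cc(O)c1C(=O)O | target

**Total step count:** 12. **Longest linear sequence:** 9 steps (1, 3, 4, 5, 8, 9, 10, 11, 12).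

**Steps most likely to fail**

**Step 9.**
- What may go wrong: conjugate addition to a β-substituted enone whose α-oxygen feeds electron density to the β-carbon may be slow or may revert. Acyl transfer from the enol lactone to the C5 enolate, or γ-deprotonation with opening of the dioxolane, may then take over.
- Fallback: this sets out from 14, 16 and 9 and comes back at 22. It removes the aryloxy group and ring B from the annulation and forms the ether afterwards.
- Aldehyde 14 is olefinated with 1-(triphenylphosphoranylidene)propan-2-one (Wittig, CH2Cl2) to (E)-5-(2-pentyl-1,3-dioxolan-2-yl)pent-3-en-2-one F1.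
- The same malonate annulation with 16, now on an α-unsubstituted acceptor, gives benzyl 2,4-dioxo-6-[(2-pentyl-1,3-dioxolan-2-yl)methyl]cyclohexane-1-carboxylate F2.
- Dehydrogenation as in step 10 gives benzyl 2,4-dihydroxy-6-[(2-pentyl-1,3-dioxolan-2-yl)methyl]benzoate F3.
- NBS in MeCN at 0 °C should brominate C5, para to the chelated C2 hydroxyl, to benzyl 5-bromo-2,4-dihydroxy-6-[(2-pentyl-1,3-dioxolan-2-yl)methyl]benzoate F4.
- Benzyl bromide and K2CO3 cap both phenols to benzyl 2,4-bis(benzyloxy)-5-bromo-6-[(2-pentyl-1,3-dioxolan-2-yl)methyl]benzoate F5.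
- An Ullmann ether coupling with 9 (CuI, N,N-dimethylglycine, Cs2CO3, dioxane, 100 °C) forms the C5–O bond in benzyl 2,4-bis(benzyloxy)-5-[(6-methoxy-1-oxo-3-pentyl-1H-isochromen-8-yl)oxy]-6-[(2-pentyl-1,3-dioxolan-2-yl)methyl]benzoate F6.
- Hydrolysis as in step 11 gives benzyl 2,4-bis(benzyloxy)-5-[(6-methoxy-1-oxo-3-pentyl-1H-isochromen-8-yl)oxy]-6-(2-oxoheptyl)benzoate F7. Hydrogenolysis of all three benzyl groups then gives 22.

**Step 10.**
- What may go wrong: hydride abstraction may stall. The product, in which the C2 hydroxyl is para to the C5 aryloxy group, may also be oxidised further with loss of the aryloxy group.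
- Fallback: this sets out from 19 and comes back at 20. It replaces hydride abstraction by halogenation and dehydrohalogenation.
- One equivalent of NBS (CH2Cl2, 0 °C) should react at the strongly enolised C3 in preference to ring B. This gives benzyl 3-bromo-5-[(6-methoxy-1-oxo-3-pentyl-1H-isochromen-8-yl)oxy]-2,4-dioxo-6-[(2-pentyl-1,3-dioxolan-2-yl)methyl]cyclohexane-1-carboxylate F8.
- Heating F8 with LiBr and Li2CO3 in DMF (80 °C) removes hydrogen bromide and gives 20.

**Step 5.**
- What may go wrong: the peri hydrogen bond to the lactone carbonyl may slow ylide formation at the phenol oxygen. Carbene dimerisation, Wolff rearrangement or cyclopropanation of the C3=C4 bond may then consume the diazo compound.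
- Fallback: this sets out from 9 and comes back at 15, bypassing 11. It replaces carbenoid insertion and olefination by SN2 alkylation and condensation.
- Alkylation of 9 with chloroacetone (K2CO3, KI cat., acetone, reflux) gives 6-methoxy-8-(2-oxopropoxy)-3-pentyl-1H-isochromen-1-one F9.
- F9 is condensed with 14 under piperidinium acetate (toluene, 4 Å molecular sieves, 60 °C). Reaction is expected at the more acidic OCH2 position, giving 15 directly.

**Further compounds**
F1 | step 9 | (E)-5-(2-pentyl-1,3-dioxolan-2-yl)pent-3-en-2-one | CC(=O)/C=C/CC1(CCCCC)OCCO1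
F2 | step 9 | benzyl 2,4-dioxo-6-[(2-pentyl-1,3-dioxolan-2-yl)methyl]cyclohexane-1-carboxylate | O=C(OCc1ccccc1)C1C(=O)CC(=O)CC1CC1(CCCCC)OCCO1
F3 | step 9 | benzyl 2,4-dihydroxy-6-[(2-pentyl-1,3-dioxolan-2-yl)methyl]benzoate | O=C(OCc1ccccc1)c1c(O)cc(O)cc1CC1(CCCCC)OCCO1
F4 | step 9 | benzyl 5-bromo-2,4-dihydroxy-6-[(2-pentyl-1,3-dioxolan-2-yl)methyl]benzoate | O=C(OCc1ccccc1)c1c(O)cc(O)c(Br)c1CC1(CCCCC)OCCO1
F5 | step 9 | benzyl 2,4-bis(benzyloxy)-5-bromo-6-[(2-pentyl-1,3-dioxolan-2-yl)methyl]benzoate | O=C(OCc1ccccc1)c1c(OCc2ccccc2)cc(OCc2ccccc2)c(Br)c1CC1(CCCCC)OCCO1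
F6 | step 9 | benzyl 2,4-bis(benzyloxy)-5-[(6-methoxy-1-oxo-3-pentyl-1H-isochromen-8-yl)oxy]-6-[(2-pentyl-1,3-dioxolan-2-yl)methyl]benzoate | O=C(OCc1ccccc1)c1c(OCc2ccccc2)cc(OCc2ccccc2)c(Oc2cc(OC)cc3cc(CCCCC)oc(=O)c23)c1CC1(CCCCC)OCCO1
F7 | step 9 | benzyl 2,4-bis(benzyloxy)-5-[(6-methoxy-1-oxo-3-pentyl-1H-isochromen-8-yl)oxy]-6-(2-oxoheptyl)benzoate | CCCCCC(=O)Cc1c(Oc2cc(OC)cc3cc(CCCCC)oc(=O)c23)c(OCc2ccccc2)cc(OCc2ccccc2)c1C(=O)OCc1ccccc1
F8 | step 10 | benzyl 3-bromo-5-[(6-methoxy-1-oxo-3-pentyl-1H-isochromen-8-yl)oxy]-2,4-dioxo-6-[(2-pentyl-1,3-dioxolan-2-yl)methyl]cyclohexane-1-carboxylate | O=C(OCc1ccccc1)C1C(=O)C(Br)C(=O)C(Oc2cc(OC)cc3cc(CCCCC)oc(=O)c23)C1CC1(CCCCC)OCCO1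
F9 | step 5 | 6-methoxy-8-(2-oxopropoxy)-3-pentyl-1H-isochromen-1-one | CC(=O)COc1cc(OC)cc2cc(CCCCC)oc(=O)c12
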